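A direct plan would bring all seven rings in as methylated arenes and make the six diaryl ether bonds one after another, each time between a di-ortho-substituted phenoxide such as 4-iodo-2,6-dimethoxyphenol A1 and an aryl(2,4,6-trimethoxyphenyl)iodonium salt of the next ring or ring pair (A2 for rings B–C, A3 for rings F–G).
It would end with the octadeca-O-methyl ether A4 and remove all eighteen methyl groups in one operation.
Its weakest step would be the oxidation of each aryl iodide to the iodonium salt before every coupling: about half of all steps would only activate a ring, add no complexity, and expose ever more electron-rich oligomers to peracid and strong acid.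
The second would be the fluoride-triggered desilylation and O-arylation on tri- and pentameric material: one silyl ether would have to be cleaved beside the silyl ether of the incoming salt, so the outcome would rest on exact stoichiometry at the most valuable stage.
The third, and the one least welcome on late material, would be the cleavage of eighteen aryl methyl ethers with a large excess of BBr3: incomplete demethylation, ring bromination and air oxidation of the polyphenol in acid would all cost heptamer that could not be recovered.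
No stereocentre and no ring closure would be at risk; the cost would lie in steps per bond and in the end game.

**Plan of the new route**
The retrosynthesis would cut no aryl–oxygen bond: it cuts the C2–C3 bond of each linking ring B, D and F, which opens these rings to triketide chains that are carried, closed on oxygen, as 2-pyrones.
The feature that allows this: rings B, D and F each show the phloroglucinol pattern of a triketide (OH on C1 and C3, ether oxygen on C5), and their fourth oxygen sits on C2, the carbon that is the methyl end of triacetic acid lactone; a 4-aryloxy-6-(aryloxymethyl)-2-pyrone is thus an isomer of a 2,5-bis(aryloxy)benzene-1,3-diol.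
Rings A, C, E and G would come from benzylated phenols and be strung together through three 4-bromo-6-(bromomethyl)-2-pyrone units by phenoxide substitutions only: SN2 at CH2Br by the unhindered oxygen, addition–elimination at C4 by the hindered one, with a formyl group as the masked second oxygen of rings C and E.
Rings B, D and F would then arise last and together, by one base-induced isomerisation of the tris-pyrone (ring opening, Claisen closure); hydrogenolysis of twelve benzyl ethers would finish.
No ring would be activated at iodine, no silyl ether would have to be told from another, and no methyl ether would have to be cleaved.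
Key step: step 14

Assumption: 3,4,5-tris(benzyloxy)benzaldehyde, 1,3,5-tris(benzyloxy)benzene and 4-hydroxy-6-methyl-2H-pyran-2-one are taken as purchasable; the first two are otherwise one benzylation away from the parent phenols.

**Route**

Step 1
Reactants: 1 3,4,5-tris(benzyloxy)benzaldehyde
Product: 3 3,4,5-tris(benzyloxy)phenol, via 3,4,5-tris(benzyloxy)phenyl formate 2 (not isolated)
Conditions: mCPBA, CH2Cl2, 0 °C to rt; then K2CO3 (cat.), MeOH, rt
Reagents that add atoms: 3-chloroperbenzoic acid O=C(OO)c1cccc(Cl)c1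
Why: Baeyer–Villiger oxidation in its Dakin sense: the electron-rich trioxygenated aryl group migrates to oxygen and the resulting formate is cleaved by methanolysis.

Step 2
Reactants: 3 3,4,5-tris(benzyloxy)phenol
Product: 4 6-hydroxy-2,3,4-tris(benzyloxy)benzaldehyde
Conditions: MgCl2, Et3N, paraformaldehyde, MeCN, reflux
Reagents that add atoms: formaldehyde (as paraformaldehyde) C=O
Why: Magnesium-phenoxide-directed ortho-formylation (a second equivalent of formaldehyde acts as hydride acceptor), which can only reach the two equivalent ortho positions because the para position carries a benzyloxy group.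

Step 3
Reactants: 5 4-hydroxy-6-methyl-2H-pyran-2-one
Product: 6 4-bromo-6-methyl-2H-pyran-2-one
Conditions: Bu4NBr, P2O5, toluene, 100 °C
Reagents that add atoms: tetrabutylammonium bromide CCCC[N+](CCCC)(CCCC)CCCC.[Br-]
Why: Dehydrative bromination of a vinylogous acid: the 4-OH is activated as a phosphate and replaced by bromide through addition–elimination at C4.

Step 4
Reactants: 6 4-bromo-6-methyl-2H-pyran-2-one
Product: 7 4-bromo-6-(bromomethyl)-2H-pyran-2-one
Conditions: NBS, AIBN (cat.), PhCF3, reflux
Reagents that add atoms: N-bromosuccinimide O=C1CCC(=O)N1Br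
Why: Wohl–Ziegler radical bromination at the only allylic C–H bonds, those of the 6-methyl group, a reaction type established for 4-alkoxy-6-methyl-2-pyrones.

Step 5
Reactants: 4 6-hydroxy-2,3,4-tris(benzyloxy)benzaldehyde; 7 4-bromo-6-(bromomethyl)-2H-pyran-2-one
Product: 8 2,3,4-tris(benzyloxy)-6-[(4-bromo-2-oxo-2H-pyran-6-yl)methoxy]benzaldehyde
Conditions: K2CO3, MeCN, 0 °C to rt
Reagents that add atoms: none
Why: Williamson ether synthesis: SN2 displacement of the allylic primary bromide should outrun addition–elimination at C4 for the weakly nucleophilic, hydrogen-bonded salicylaldehyde phenoxide at low temperature.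

Step 6
Reactants: 3 3,4,5-tris(benzyloxy)phenol; 7 4-bromo-6-(bromomethyl)-2H-pyran-2-one
Product: 9 4-bromo-6-{[3,4,5-tris(benzyloxy)phenoxy]methyl}-2H-pyran-2-one
Conditions: K2CO3, MeCN, 0 °C
Reagents that add atoms: none
Why: Williamson ether synthesis at the allylic bromide, run cold and without excess phenol so that the vinylic bromide at C4 is kept for the later coupling.

Step 7
Reactants: 10 1,3,5-tris(benzyloxy)benzene
Product: 12 2,4,6-tris(benzyloxy)benzaldehyde, via aryl iminium chloride 11 (not isolated)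
Conditions: POCl3, DMF, 0 °C to rt; then aq. NaOAc
Reagents that add atoms: N,N-dimethylformamide CN(C)C=O; water O
Why: Vilsmeier–Haack formylation of a phloroglucinol triether, whose three free positions are equivalent and whose ring is deactivated once the first iminium group is in place.

Step 8
Reactants: 12 2,4,6-tris(benzyloxy)benzaldehyde
Product: 14 2,4,6-tris(benzyloxy)phenol, via 2,4,6-tris(benzyloxy)phenyl formate 13 (not isolated)
Conditions: mCPBA, CH2Cl2, 0 °C to rt; then K2CO3 (cat.), MeOH, rt
Reagents that add atoms: 3-chloroperbenzoic acid O=C(OO)c1cccc(Cl)c1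
Why: Dakin-type Baeyer–Villiger oxidation with migration of the 2,4,6-trioxygenated aryl group, followed by methanolysis of the formate.

Step 9
Reactants: 14 2,4,6-tris(benzyloxy)phenol; 8 2,3,4-tris(benzyloxy)-6-[(4-bromo-2-oxo-2H-pyran-6-yl)methoxy]benzaldehyde
Product: 15 2,3,4-tris(benzyloxy)-6-({2-oxo-4-[2,4,6-tris(benzyloxy)phenoxy]-2H-pyran-6-yl}methoxy)benzaldehyde (ring A–pyrone B–ring C aldehyde)
Conditions: Cs2CO3, MeCN, 25–40 °C, Ar
Reagents that add atoms: none
Why: Nucleophilic vinylic substitution by addition–elimination: the di-ortho-substituted phenoxide adds to C4 of the 4-bromo-2-pyrone (a vinylogous acyl bromide) and bromide leaves, so no aromatic ring needs activation, and the temperature is held at or below 40 °C so that aldol closure of the aryloxymethyl group onto the aldehyde (Rap–Stoermer type) stays slow.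

Step 10
Reactants: 15 ring A–pyrone B–ring C aldehyde
Product: 17 6-{[3,4,5-tris(benzyloxy)-2-hydroxyphenoxy]methyl}-4-[2,4,6-tris(benzyloxy)phenoxy]-2H-pyran-2-one (ring A–pyrone B–ring C phenol), via aryl formate 16 (not isolated)
Conditions: mCPBA, NaHCO3, CH2Cl2, 0 °C to rt; then satd. aq. NaHCO3, MeOH/THF, rt
Reagents that add atoms: 3-chloroperbenzoic acid O=C(OO)c1cccc(Cl)c1
Why: Dakin-type Baeyer–Villiger oxidation unmasks the second oxygen of ring C: the tetraoxygenated aryl group migrates, the electron-poor pyrone double bonds should not be epoxidised, and the formate is hydrolysed near pH 8 so that no alkoxide meets the pyrone.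

Step 11
Reactants: 17 ring A–pyrone B–ring C phenol; 8 2,3,4-tris(benzyloxy)-6-[(4-bromo-2-oxo-2H-pyran-6-yl)methoxy]benzaldehyde
Product: 18 ring A–pyrone B–ring C–pyrone D–ring E aldehyde (the phenolic oxygen of 17 bonded to C4 of the pyrone of 8)
Conditions: Cs2CO3, MeCN, 25–40 °C, Ar
Reagents that add atoms: none
Why: Addition–elimination at C4 of the bromopyrone, which as a vinylogous acyl bromide should react much faster with the hindered phenoxide than the 4-aryloxypyrone already present in 17.

Step 12
Reactants: 18 ring A–pyrone B–ring C–pyrone D–ring E aldehyde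
Product: 20 ring A–pyrone B–ring C–pyrone D–ring E phenol (CHO of 18 replaced by OH), via aryl formate 19 (not isolated)
Conditions: mCPBA, NaHCO3, CH2Cl2, 0 °C to rt; then satd. aq. NaHCO3, MeOH/THF, rt
Reagents that add atoms: 3-chloroperbenzoic acid O=C(OO)c1cccc(Cl)c1
Why: Dakin-type Baeyer–Villiger oxidation with aryl migration, as in step 10, unmasks the second oxygen of ring E.

Step 13
Reactants: 20 ring A–pyrone B–ring C–pyrone D–ring E phenol; 9 4-bromo-6-{[3,4,5-tris(benzyloxy)phenoxy]methyl}-2H-pyran-2-one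
Product: 21 tris-pyrone (the phenolic oxygen of 20 bonded to C4 of the pyrone of 9)
Conditions: Cs2CO3, MeCN, 25–40 °C, Ar
Reagents that add atoms: none
Why: Addition–elimination of the hindered phenoxide at C4 of the bromopyrone completes the chain of four benzene rings and three pyrones.

Step 14
Reactants: 21 tris-pyrone
Product: 23 dodeca-O-benzyl ether of the target (three benzyloxy groups on each of rings A/C/E/G; two free hydroxyls on each of rings B/D/F), via tris(keto ester) 22 (not isolated)
Conditions: Mg(OMe)2 (excess), MeOH/THF, 65 °C, Ar; then cold aq. HCl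
Reagents that add atoms: none
Why: Proposed new method: methoxide delivered by Mg(OMe)2 should add to each lactone carbonyl and open the 2-pyrone to a magnesium-chelated methyl (E)-3-aryloxy-5-oxohex-2-enoate, whose ketone enolises towards the aryloxymethyl carbon, which then attacks the ester carbonyl; loss of methoxide and enolisation give the benzene-1,3-diol, so each pyrone is isomerised to ring B, D or F with the lactone and ring oxygens becoming the two phenolic hydroxyls. The closest known reactions are the aromatisation of 6-(2-oxoalkyl)-4-hydroxy-2-pyrones to acylphloroglucinols with methanolic Mg(OMe)2 (polyketide-type Claisen cyclisation) and the alkoxide cyclisation of 5-oxohexanoates to cyclohexane-1,3-diones; here the attacking carbon is activated by only one ketone and the aryloxy group, which is the untested point. Each of the three rings closes by a Claisen condensation of Dieckmann type (6-exo-trig attack of the enolate carbon on the ester). No stereocentre is formed. C- over O-acylation is needed and should be secured because O-acylation only regenerates the pyrone, which methoxide reopens, whereas the magnesium phenoxide of the arene is a thermodynamic sink. Attack of methoxide at C2 instead of substitution at C4 is needed and should be secured by the two ortho substituents of every C4 aryloxy group (rings A, C and E), which shield C4; an aldol closure cannot compete because the chain holds no second ketone.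

Step 15
Reactants: 23 dodeca-O-benzyl ether of the target
Product: 24 CNP0292517.0 (target)
Conditions: H2 (1 atm), Pd(OH)2 on carbon, degassed THF/MeOH, rt; filtration and reversed-phase purification under Ar
Reagents that add atoms: none
Why: Heterogeneous hydrogenolysis of twelve benzyl aryl ethers under neutral conditions; the diaryl ether bonds are inert and toluene is the only by-product.

**Compound list**

1 | 3,4,5-tris(benzyloxy)benzaldehyde | O=Cc1cc(OCc9ccccc9)c(OCc9ccccc9)c(OCc9ccccc9)c1 | starting material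
2 | 3,4,5-tris(benzyloxy)phenyl formate | O=COc1cc(OCc9ccccc9)c(OCc9ccccc9)c(OCc9ccccc9)c1 | intermediate (not isolated)
3 | 3,4,5-tris(benzyloxy)phenol (ring G phenol) | Oc1cc(OCc9ccccc9)c(OCc9ccccc9)c(OCc9ccccc9)c1 | intermediate
4 | 6-hydroxy-2,3,4-tris(benzyloxy)benzaldehyde (ring C/E unit; CHO is the masked second oxygen) | O=Cc1c(O)cc(OCc9ccccc9)c(OCc9ccccc9)c1OCc9ccccc9 | intermediate
5 | 4-hydroxy-6-methyl-2H-pyran-2-one (triacetic acid lactone) | CC1=CC(O)=CC(=O)O1 | starting material
6 | 4-bromo-6-methyl-2H-pyran-2-one | CC1=CC(Br)=CC(=O)O1 | intermediate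
7 | 4-bromo-6-(bromomethyl)-2H-pyran-2-one | BrCC1=CC(Br)=CC(=O)O1 | intermediate
8 | 2,3,4-tris(benzyloxy)-6-[(4-bromo-2-oxo-2H-pyran-6-yl)methoxy]benzaldehyde | O=Cc1c(OCC2=CC(Br)=CC(=O)O2)cc(OCc9ccccc9)c(OCc9ccccc9)c1OCc9ccccc9 | intermediate
9 | 4-bromo-6-{[3,4,5-tris(benzyloxy)phenoxy]methyl}-2H-pyran-2-one | BrC1=CC(=O)OC(COc2cc(OCc9ccccc9)c(OCc9ccccc9)c(OCc9ccccc9)c2)=C1 | intermediate
10 | 1,3,5-tris(benzyloxy)benzene | c1c(OCc9ccccc9)cc(OCc9ccccc9)cc1OCc9ccccc9 | starting material
11 | N-methyl-N-{[2,4,6-tris(benzyloxy)phenyl]methylidene}methanaminium chloride | C[N+](C)=Cc1c(OCc9ccccc9)cc(OCc9ccccc9)cc1OCc9ccccc9.[Cl-] | intermediate (not isolated)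
12 | 2,4,6-tris(benzyloxy)benzaldehyde | O=Cc1c(OCc9ccccc9)cc(OCc9ccccc9)cc1OCc9ccccc9 | intermediate
13 | 2,4,6-tris(benzyloxy)phenyl formate | O=COc1c(OCc9ccccc9)cc(OCc9ccccc9)cc1OCc9ccccc9 | intermediate (not isolated)
14 | 2,4,6-tris(benzyloxy)phenol (ring A phenol) | Oc1c(OCc9ccccc9)cc(OCc9ccccc9)cc1OCc9ccccc9 | intermediate
15 | 2,3,4-tris(benzyloxy)-6-({2-oxo-4-[2,4,6-tris(benzyloxy)phenoxy]-2H-pyran-6-yl}methoxy)benzaldehyde | O=Cc1c(OCC2=CC(Oc3c(OCc9ccccc9)cc(OCc9ccccc9)cc3OCc9ccccc9)=CC(=O)O2)cc(OCc9ccccc9)c(OCc9ccccc9)c1OCc9ccccc9 | intermediate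
16 | 2,3,4-tris(benzyloxy)-6-({2-oxo-4-[2,4,6-tris(benzyloxy)phenoxy]-2H-pyran-6-yl}methoxy)phenyl formate | O=COc1c(OCC2=CC(Oc3c(OCc9ccccc9)cc(OCc9ccccc9)cc3OCc9ccccc9)=CC(=O)O2)cc(OCc9ccccc9)c(OCc9ccccc9)c1OCc9ccccc9 | intermediate (not isolated)
17 | 6-{[3,4,5-tris(benzyloxy)-2-hydroxyphenoxy]methyl}-4-[2,4,6-tris(benzyloxy)phenoxy]-2H-pyran-2-one | Oc1c(OCC2=CC(Oc3c(OCc9ccccc9)cc(OCc9ccccc9)cc3OCc9ccccc9)=CC(=O)O2)cc(OCc9ccccc9)c(OCc9ccccc9)c1OCc9ccccc9 | intermediate
18 | ring A–pyrone B–ring C–pyrone D–ring E aldehyde (17 with its phenolic oxygen on C4 of a 2-pyrone whose C6 bears CH2O bonded to C6 of 2,3,4-tris(benzyloxy)benzaldehyde) | O=Cc1c(OCC2=CC(Oc3c(OCC4=CC(Oc5c(OCc9ccccc9)cc(OCc9ccccc9)cc5OCc9ccccc9)=CC(=O)O4)cc(OCc9ccccc9)c(OCc9ccccc9)c3OCc9ccccc9)=CC(=O)O2)cc(OCc9ccccc9)c(OCc9ccccc9)c1OCc9ccccc9 | intermediate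
19 | aryl formate of the ring A–pyrone B–ring C–pyrone D–ring E unit (CHO of 18 replaced by OCHO) | O=COc1c(OCC2=CC(Oc3c(OCC4=CC(Oc5c(OCc9ccccc9)cc(OCc9ccccc9)cc5OCc9ccccc9)=CC(=O)O4)cc(OCc9ccccc9)c(OCc9ccccc9)c3OCc9ccccc9)=CC(=O)O2)cc(OCc9ccccc9)c(OCc9ccccc9)c1OCc9ccccc9 | intermediate (not isolated)
20 | ring A–pyrone B–ring C–pyrone D–ring E phenol (CHO of 18 replaced by OH) | Oc1c(OCC2=CC(Oc3c(OCC4=CC(Oc5c(OCc9ccccc9)cc(OCc9ccccc9)cc5OCc9ccccc9)=CC(=O)O4)cc(OCc9ccccc9)c(OCc9ccccc9)c3OCc9ccccc9)=CC(=O)O2)cc(OCc9ccccc9)c(OCc9ccccc9)c1OCc9ccccc9 | intermediate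
21 | tris-pyrone: rings A, C, E, G as tris(benzyloxy)aryl units joined through three 2-pyrones, each bearing the hindered aryloxy group on C4 and the aryloxymethyl group on C6 | c9ccccc9COc1cc(OCc9ccccc9)c(OC2=CC(=O)OC(COc3cc(OCc9ccccc9)c(OCc9ccccc9)c(OCc9ccccc9)c3OC3=CC(=O)OC(COc4cc(OCc9ccccc9)c(OCc9ccccc9)c(OCc9ccccc9)c4OC4=CC(=O)OC(COc5cc(OCc9ccccc9)c(OCc9ccccc9)c(OCc9ccccc9)c5)=C4)=C3)=C2)c(OCc9ccccc9)c1 | intermediate
22 | tris(keto ester): each pyrone of 21 opened to a methyl (E)-3-aryloxy-6-aryloxy-5-oxohex-2-enoate | c9ccccc9COc1cc(OCc9ccccc9)c(O/C(=C/C(=O)OC)CC(=O)COc2cc(OCc9ccccc9)c(OCc9ccccc9)c(OCc9ccccc9)c2O/C(=C/C(=O)OC)CC(=O)COc2cc(OCc9ccccc9)c(OCc9ccccc9)c(OCc9ccccc9)c2O/C(=C/C(=O)OC)CC(=O)COc2cc(OCc9ccccc9)c(OCc9ccccc9)c(OCc9ccccc9)c2)c(OCc9ccccc9)c1 | intermediate (not isolated)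
23 | dodeca-O-benzyl ether of the target (rings A, C, E, G benzylated; the six hydroxyls of rings B, D, F free) | c9ccccc9COc1cc(OCc9ccccc9)c(Oc2cc(O)c(Oc3cc(OCc9ccccc9)c(OCc9ccccc9)c(OCc9ccccc9)c3Oc3cc(O)c(Oc4cc(OCc9ccccc9)c(OCc9ccccc9)c(OCc9ccccc9)c4Oc4cc(O)c(Oc5cc(OCc9ccccc9)c(OCc9ccccc9)c(OCc9ccccc9)c5)c(O)c4)c(O)c3)c(O)c2)c(OCc9ccccc9)c1 | intermediate
24 | CNP0292517.0 (achiral heptameric fuhalol-type phlorotannin) | Oc1cc(O)c(Oc2cc(O)c(Oc3cc(O)c(O)c(O)c3Oc3cc(O)c(Oc4cc(O)c(O)c(O)c4Oc4cc(O)c(Oc5cc(O)c(O)c(O)c5)c(O)c4)c(O)c3)c(O)c2)c(O)c1 | target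

**Count and risks**

Total steps: 15. Longest linear sequence: 10 steps (1, 2, 5, 9, 10, 11, 12, 13, 14, 15).

Steps most likely to fail:

1. Step 14 (Proposed new method). The ring-opened keto esters may simply re-close on oxygen to the pyrones faster than the weakly activated aryloxymethyl carbon attacks the ester, or methoxide may displace a hindered aryloxide from C4 and cut the chain; three such events must all succeed on one molecule. The fallback gives up the pyrones and uses known diaryl ether chemistry. It sets out from phenol 14. O-arylation of 14 with the ring B–C iodonium tosylate A2 (Cs2CO3, MeCN, 45 °C) should give triisopropyl{6-[2,6-dimethoxy-4-(2,4,6-tris(benzyloxy)phenoxy)phenoxy]-2,3,4-trimethoxyphenoxy}silane F1. Bu4NF in THF should free the trimeric phenol F2. A second arylation with A2 under the same conditions should give the pentameric silyl ether F3, and Bu4NF the pentameric phenol F4. Arylation of F4 with the ring F–G iodonium tosylate A3 should give the heptamer with three benzyl and fifteen methyl ethers F5. BBr3 in CH2Cl2 (−78 °C to rt) would cleave both kinds of ether, and the fallback comes back to the route at the target 24.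

2. Step 5 (and likewise step 6). The phenoxide may add at C4 and displace the vinylic bromide, or react at both bromides, instead of displacing only the allylic one; over-bromination in step 4 would feed the same problem. The fallback sets out from 6 and avoids any phenoxide. Allylic oxidation of the 6-methyl group with SeO2 (dioxane, 160 °C, sealed) should give 4-bromo-2-oxo-2H-pyran-6-carbaldehyde F6. Reduction with NaBH(OAc)3 (THF/AcOH, rt) should give 4-bromo-6-(hydroxymethyl)-2H-pyran-2-one F7. Mitsunobu etherification of phenol 4 with F7 (PPh3, diisopropyl azodicarboxylate, THF, 0 °C) comes back to the route at 8; the same alcohol and phenol 3 would give 9.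

3. Step 11 (and likewise step 13). The pyrone-bearing phenoxide may add to an aryloxypyrone already in the chain (exchange of aryloxides between molecules, or 1,6-addition to its own pyrone), and the base may start aldol closure of the aryloxymethyl group of 8 onto its neighbouring aldehyde. The fallback changes the order of bond formation at this junction and sets out from 17. The phenoxide of 17 would first be joined to the simple alcohol 4-bromo-6-(hydroxymethyl)-2H-pyran-2-one F7 (made from 6 as above; Cs2CO3, MeCN, rt, F7 in excess) to give the 4-aryloxy-6-(hydroxymethyl)pyrone F8, with no aldehyde present under base. The salicylaldehyde 4 would then be attached under neutral Mitsunobu conditions (PPh3, diisopropyl azodicarboxylate, THF, 0 °C), which comes back to the route at 18.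

**Further compounds**

F1 | step 14 | triisopropyl{6-[2,6-dimethoxy-4-(2,4,6-tris(benzyloxy)phenoxy)phenoxy]-2,3,4-trimethoxyphenoxy}silane | c9ccccc9COc1cc(OCc9ccccc9)c(Oc2cc(OC)c(Oc3cc(OC)c(OC)c(OC)c3O[Si](C(C)C)(C(C)C)C(C)C)c(OC)c2)c(OCc9ccccc9)c1
F2 | step 14 | 6-[2,6-dimethoxy-4-(2,4,6-tris(benzyloxy)phenoxy)phenoxy]-2,3,4-trimethoxyphenol | c9ccccc9COc1cc(OCc9ccccc9)c(Oc2cc(OC)c(Oc3cc(OC)c(OC)c(OC)c3O)c(OC)c2)c(OCc9ccccc9)c1
F3 | step 14 | ring A–B–C–D–E silyl ether (oxygen of F2 bonded to C1 of a 3,5-dimethoxy-1,4-phenylene ring D whose 4-oxygen carries the 3,4,5-trimethoxy-2-(triisopropylsilyloxy)phenyl ring E) | c9ccccc9COc1cc(OCc9ccccc9)c(Oc2cc(OC)c(Oc3cc(OC)c(OC)c(OC)c3Oc3cc(OC)c(Oc4cc(OC)c(OC)c(OC)c4O[Si](C(C)C)(C(C)C)C(C)C)c(OC)c3)c(OC)c2)c(OCc9ccccc9)c1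
F4 | step 14 | ring A–B–C–D–E phenol (F3 with OH in place of the silyloxy group) | c9ccccc9COc1cc(OCc9ccccc9)c(Oc2cc(OC)c(Oc3cc(OC)c(OC)c(OC)c3Oc3cc(OC)c(Oc4cc(OC)c(OC)c(OC)c4O)c(OC)c3)c(OC)c2)c(OCc9ccccc9)c1
F5 | step 14 | tri-O-benzyl pentadeca-O-methyl ether of the target (benzyl groups on ring A) | c9ccccc9COc1cc(OCc9ccccc9)c(Oc2cc(OC)c(Oc3cc(OC)c(OC)c(OC)c3Oc3cc(OC)c(Oc4cc(OC)c(OC)c(OC)c4Oc4cc(OC)c(Oc5cc(OC)c(OC)c(OC)c5)c(OC)c4)c(OC)c3)c(OC)c2)c(OCc9ccccc9)c1
F6 | step 5 | 4-bromo-2-oxo-2H-pyran-6-carbaldehyde | O=CC1=CC(Br)=CC(=O)O1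
F7 | step 5 | 4-bromo-6-(hydroxymethyl)-2H-pyran-2-one | OCC1=CC(Br)=CC(=O)O1
F8 | step 11 | 6-(hydroxymethyl)-2-pyrone carrying on C4 the phenolic oxygen of 17 | OCC1=CC(Oc2c(OCC3=CC(Oc4c(OCc9ccccc9)cc(OCc9ccccc9)cc4OCc9ccccc9)=CC(=O)O3)cc(OCc9ccccc9)c(OCc9ccccc9)c2OCc9ccccc9)=CC(=O)O1
A1 | direct plan | 4-iodo-2,6-dimethoxyphenol | COc1cc(I)cc(OC)c1O
A2 | direct plan | {3,5-dimethoxy-4-[3,4,5-trimethoxy-2-(triisopropylsilyloxy)phenoxy]phenyl}(2,4,6-trimethoxyphenyl)iodonium tosylate | COc1cc([I+]c2c(OC)cc(OC)cc2OC)cc(OC)c1Oc1cc(OC)c(OC)c(OC)c1O[Si](C(C)C)(C(C)C)C(C)C.Cc1ccc(cc1)S(=O)(=O)[O-]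
A3 | direct plan | [3,5-dimethoxy-4-(3,4,5-trimethoxyphenoxy)phenyl](2,4,6-trimethoxyphenyl)iodonium tosylate | COc1cc([I+]c2c(OC)cc(OC)cc2OC)cc(OC)c1Oc1cc(OC)c(OC)c(OC)c1.Cc1ccc(cc1)S(=O)(=O)[O-]
A4 | direct plan | octadeca-O-methyl ether of the target | COc1cc(OC)c(Oc2cc(OC)c(Oc3cc(OC)c(OC)c(OC)c3Oc3cc(OC)c(Oc4cc(OC)c(OC)c(OC)c4Oc4cc(OC)c(Oc5cc(OC)c(OC)c(OC)c5)c(OC)c4)c(OC)c3)c(OC)c2)c(OC)c1
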